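## Structural features

The target is a 3,3'-linked pair of 4-(4-hydroxyphenyl)chroman-2-ones: ring A is the lactone fused to a 5,7-dihydroxybenzene (O1, C2–C4, C4a–C8a), and ring B is the lactone fused to a fully oxygenated 5',6',7',8'-tetrahydroxybenzene (primed atoms). Four contiguous stereocentres run C4–C3–C3'–C4' with configuration 4R,3R,3'S,4'R: the C4 aryl and the C3 substituent are trans in ring A, the corresponding pair is cis in ring B, and C4 and C4' have the same configuration. C3 and C3' are α to aryl lactone carbonyls and epimerise easily; the cis relationship in ring B is the less stable one and must not meet base. The aryl lactones are opened by nucleophiles, the tetrahydroxylated benzo ring of ring B is air-sensitive, and the open form carries nine phenolic hydroxyls. The real difficulty is that a nearly C2-symmetric connectivity hides an unsymmetrical stereotetrad: a meso-type C3/C3' core between two like-configured benzylic carbons that carry two different, very electron-rich arenes. The key step uses the fact that C2–C3–C3'–C2' is a succinate whose C3 and C3' each carry a benzylic carbon (C4, C4') with the same 4-oxygenated phenyl group, so that the core maps onto a symmetric bis(benzylidene)succinic anhydride to which the benzo rings of rings A and B are added as nucleophiles at C4 and C4', with O1' closing ring B on C2'.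

## Logic of the disconnections

24 to 22: the O1–C2 lactone bond of ring A and all O–CH3 bonds are cut (through 23). Every phenol is carried as a methyl ether, and ring A stays open until the end, because a closed ring A would place its C4 aryl on the alkene face opposite to the C4' aryl and cancel the facial bias needed earlier. The forward step must cleave ten O–CH3 bonds and lactonise without base, so that the cis C3' centre survives.

22 to 21: the C3–H and C3'–H bonds are cut to give a Z-alkene exocyclic to ring B. One syn addition of hydrogen then sets both centres relative to C4'. The forward step must add from the face anti to the C4' aryl and must not move the double bond towards C4 or C4'.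

21 to 18: the O1'–C2' lactone bond and the ester O–CH3 bond are cut, which leads back to a cyclic maleic anhydride that fixes the Z geometry by its ring. The forward step must free the ring B phenol and capture the ring-opened acid without base, because the C4 and C4' hydrogens of 18 are vinylogously acidic.

18 to 16: the C3=C3' π bond is removed. Both uncontrolled centres of the key-step product disappear here, so 18 is a single stereoisomer. The forward dehydrogenation must be regiodefined between the two former α-carbons and must spare the benzylic C4–H and C4'–H.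

16 to 13: the anhydride C–O bond and the carbonate on O1' are cut, which returns the lactone acid. The anhydride is needed as the cyclic template for the dehydrogenation. The forward step must cap the phenol before dehydration, since the free phenol would re-close ring B.

13 to 5, 10 and 11: C4'–C4a', O1'–C2' and C4–C4a are cut. Three cheap symmetric or single-site components replace the whole carbon skeleton. The forward step must give the same facial sense at both benzylidene carbons and mono-addition of each arene.

5 to 4 to 1 and 2: the anhydride C–O bond, then the C3=C4 and C3'=C4' double bonds are cut (twofold Stobbe condensation). The forward step must give the E,E geometry.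

10 to 8 to 6: the aryl C–O bond (through 9), then the aryl–CHO bond are cut. The symmetry of 6 makes the formylation regiochemically unambiguous.

## Other disconnections considered

Alternative 1: The cut is C3–C4 and O1–C2 of ring A, with ring B present as a flat 4-arylcoumarin. In the forward step the activated ester A1 acylates one enantiomer of the isothiourea benzotetramisole (2-phenyl-2,3-dihydroimidazo[2,1-b][1,3]benzothiazole), the derived ammonium enolate adds to the ortho-quinone methide released from the hydroxybenzyl alcohol A2, and lactonisation onto the phenoxide turns the catalyst over to give A3. The C3–H of A3, flanked by the lactone carbonyl and the coumarin, should settle trans to the C4 hydrogen.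
- In its favour: the enantio-determining annulation belongs to a reaction class with close precedent, and on this point the alternative is better than the chosen plan, whose asymmetric step is untested. The coumarin C3'=C4' bond is a latent cis pair that one syn hydrogenation would convert directly into cis ring B, the same logic as step 9 and its equal.
- Against it: the tetrasubstituted coumarin double bond, with aryl groups on both carbons, must read its facial bias from C3 across a freely rotating C3–C3' bond. The same C3–H is doubly activated and would erode under heat or base. A1 needs its own synthesis of a tetra-oxygenated 4-aryl-3-(carboxymethyl)coumarin.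
- Comparison: on structure, the alternative treats the two halves differently from the start, which suits the unsymmetrical stereotetrad, whereas the chosen plan uses the hidden symmetry and must break it in step 9. On mechanism, both end in a face-selective syn hydrogenation, but in 21 the controlling centre sits in the ring being reduced and in A3 it sits outside it. On step economy, about 12 to 13 steps and less convergence are expected, against 10.

Alternative 2: The cut is C2–C3 and C2'–C3', so both carbonyl carbons are introduced across a Z-alkene that already carries C4 and C4'. In the forward step zerovalent palladium, Pd(PPh3)4, inserts into the C–Cl bond of the aryl chloroformate A4, the aryloxycarbonyl–palladium adds syn across C3=C3' to close ring A, and the alkyl–palladium at C3' is intercepted by CO and methanol to give A5.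
- In its favour: all four stereocentres are present after one operation and no redox detour is needed, a point on which it is better than the chosen plan. The C3/C3' relationship follows from syn addition to a Z-alkene, the same principle as step 9 and its equal.
- Against it: A4 already contains both diarylmethine stereocentres in enantiopure form on a Z-alkene, which moves the hardest problem into the precursor. The alkyl–palladium at C3' has a doubly benzylic β-hydrogen at C4', so β-hydride elimination competes with CO insertion. Alkoxycarbonyl–palladium species add reluctantly to unactivated internal alkenes. A phosgene-derived chloroformate and pressurised CO are needed.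
- Comparison: on structure, ring B closes only after demethylation of a symmetric pentamethoxyphenyl group, which is as unambiguous as ring A closure in the chosen plan. On mechanism, the chosen key step uses polar acid-catalysed elementary steps, whereas this one strings three organometallic steps, each with a known competitor. On step economy, the endgame is shorter (one operation from A5), but the route to A4 is longer, about 12 to 14 steps overall.

Alternative 3: The cut is C3'–C4' and O1'–C2' of ring B, with ring A complete. In the forward step the activated ester A6 gives an enolate bound to the same isothiourea, which adds to the ortho-quinone methide formed from A7, and lactonisation gives A8, the octa-O-methyl ether of the target.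
- In its favour: the endgame is the most convergent. A8 needs a single cleavage of eight ethers, with no ester and no redox reset, which is better than 22. The annulation type has precedent.
- Against it: the cis (endo) outcome in ring B must be imposed by the catalyst against the trans preference and must survive the base that liberates the quinone methide, while C3 of A6 and C3' of A8 are both enolisable. The catalyst could also be acylated by the aryl lactone of ring A. A6 needs its own asymmetric synthesis.
- Comparison: on structure and stereocontrol, two separate catalyst-controlled events stand against one twofold catalyst-controlled arylation plus one substrate-controlled hydrogenation, about equal in the number of controlled elements. On mechanism, the risk falls late, on a valuable intermediate, whereas the chosen plan places it early, on cheap materials; this is the main reason for the choice made. On step economy, about 11 to 12 steps, comparable.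

Key step: step 5

Remarks on the chemistry (assumptions, one line each):
- The fulgide 5 (E,E), the phenol 10 and the lactone acid 13 (4R,4'R) map atom by atom onto the target; the single free ring carbon of 10 becomes C4a' and its hydroxyl oxygen becomes O1'.
- The aldehyde 8 has no free ortho or para hydroxyl, so the Dakin-type step is run as a Baeyer–Villiger oxidation followed by formate cleavage.
- A phosphoric acid is judged too weak for the second arylation (a free cinnamic acid), so the more acidic N-triflylphosphoramide on the same binaphthyl scaffold is used.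
- The sense of induction cannot be predicted; the (R)-catalyst is written and is exchanged for its antipode if the first adduct proves to be 4'S.
- The Z-alkylidene lactone with a free carboxylic acid (20) is expected to revert to anhydride plus phenol, so it is captured as its methyl ester 21.

## Route

Step 1
Reactants: 1 dimethyl succinate; 2 4-methoxybenzaldehyde (2.2 equiv)
Product: 4 (2E,3E)-2,3-bis(4-methoxybenzylidene)butanedioic acid, via Stobbe half-ester 3 (not isolated)
Conditions: NaOMe (3 equiv), MeOH, reflux; H2O, reflux; HCl (aq)
Reagents that add atoms: none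
Why: Twofold Stobbe condensation: each enolate adds to the aldehyde, the alkoxide lactonises onto the neighbouring ester and E1cB opening gives the arylidene carboxylate. Each aryl group ends trans to its own carboxyl for steric reasons, hence E,E.

Step 2
Reactants: 4 bis(benzylidene) diacid
Product: 5 (3E,4E)-3,4-bis(4-methoxybenzylidene)oxolane-2,5-dione (the fulgide)
Conditions: AcCl, CH2Cl2, reflux, dark
Reagents that add atoms: none
Why: Cyclodehydration of a 1,4-diacid through the mixed anhydride; no base is present, so the alkene geometry is kept. Light is excluded because fulgides photoisomerise and photocyclise.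

Step 3
Reactants: 6 1,2,3,4-tetramethoxybenzene
Product: 8 2,3,4,5-tetramethoxybenzaldehyde, via aryl iminium chloride 7 (not isolated)
Conditions: POCl3, DMF, 80 °C; H2O; NaOH (aq) to pH 6
Reagents that add atoms: N,N-dimethylformamide CN(C)C=O; water O
Why: Vilsmeier–Haack formylation of an electron-rich arene; the two free ring positions of 6 are equivalent by symmetry, so only one aldehyde can form.

Step 4
Reactants: 8 tetramethoxybenzaldehyde
Product: 10 2,3,4,5-tetramethoxyphenol, via aryl formate 9 (not isolated)
Conditions: mCPBA, CH2Cl2, 0 °C to rt; then HCl (cat.), MeOH, rt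
Reagents that add atoms: 3-chloroperoxybenzoic acid OOC(=O)c1cccc(Cl)c1
Why: Baeyer–Villiger (Dakin-type) oxidation; the electron-rich aryl group migrates in preference to hydrogen, and acid-catalysed methanolysis of the formate frees the phenol.

Step 5
Reactants: 5 E,E-fulgide (bis(para-methoxybenzylidene)succinic anhydride); 10 tetramethoxyphenol with its single free ring carbon ortho to the hydroxyl; 11 phloroglucinol trimethyl ether (sym-trimethoxybenzene)
Product: 13 ring B lactone acid 3-(4-methoxyphenyl)-2-[5,6,7,8-tetramethoxy-4-(4-methoxyphenyl)-2-oxochroman-3-yl]-3-(2,4,6-trimethoxyphenyl)propanoic acid (4R and 4'R in target numbering; C3 and C3' epimer mixture), via ring B lactone cinnamic acid 12 (not isolated)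
Conditions: (R)-3,3'-bis(2,4,6-triisopropylphenyl)-1,1'-binaphthyl-2,2'-diyl N-triflylphosphoramide (10 mol%), 5 and 10 equimolar, 4 Å MS, PhMe/CH2Cl2, −20 °C to rt, dark; then 11 in slight excess, 40 °C
Reagents that add atoms: none
Why: Proposed new method: the chiral Brønsted acid ion-pairs with a protonated anhydride carbonyl of 5 while one of its basic oxygens hydrogen-bonds the OH of 10, so that the only free ring carbon of 10 attacks the benzylidene carbon inside the chiral pocket and forms C4'–C4a', the 4-methoxyphenyl group stabilising the benzylic cation character. The phenol oxygen then opens the anhydride at the adjacent carbonyl by 6-exo-trig acyl substitution, which closes lactone ring B and releases the C2 carboxylic acid of 12. Because the anhydride is consumed, a second molecule of 10 cannot add, and the remaining α-substituted 4-methoxycinnamic acid reacts only when the stronger π-nucleophile 11 is added and the mixture is warmed, forming C4–C4a by the same protonation and arylation sequence. The closest known reaction types are acid-mediated hydroarylation with lactonisation of cinnamic and arylidenesuccinic acids by electron-rich phenols, and chiral phosphoric-acid-type Friedel–Crafts additions to unsaturated acyl acceptors; the twofold sequential use on a fulgide and a free cinnamic acid as acceptor under a chiral acid are the new elements. C4' is controlled by the catalyst in the doubly bound first addition; C4 is controlled by the same catalyst ion-paired to the protonated acid, with the existing C4' centre as a possible matched or mismatched second influence. The step needs ortho C-alkylation (secured by the single free ring position of 10, with either order of O-acylation and C-alkylation converging on 12), mono-addition of 10 (secured by the lactonisation) and no aryldihydronaphthalene ring closure of 5 (the ring carbons that would have to attack are meta to OMe, and light is excluded). C3 and C3' form without control and are erased in step 7.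

Step 6
Reactants: 13 ring B lactone acid
Product: 16 3-[(R)-{2-[(benzyloxycarbonyl)oxy]-3,4,5,6-tetramethoxyphenyl}(4-methoxyphenyl)methyl]-4-[(R)-(4-methoxyphenyl)(2,4,6-trimethoxyphenyl)methyl]oxolane-2,5-dione (cis/trans mixture), via phenol diacid 14 (not isolated), via benzyl carbonate diacid 15 (not isolated)
Conditions: LiOH, THF/H2O, rt; CbzCl, 0 °C, pH 10–11; HCl (aq) to pH 3, 0 °C; then Ac2O, 50 °C
Reagents that add atoms: benzyl chloroformate ClC(=O)OCc1ccccc1; lithium hydroxide [Li+].[OH-] (its oxygen enters the new carboxyl group of 14 and is retained in part)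
Why: Saponification opens the aryl lactone. Schotten–Baumann acylation in water caps the phenoxide while carboxylates are not permanently acylated, so ring B cannot re-close. Acetic anhydride then cyclodehydrates the 1,4-diacid; epimerisation at C3/C3' is harmless here.

Step 7
Reactants: 16 succinic anhydride benzyl carbonate
Product: 18 3-[(R)-{2-[(benzyloxycarbonyl)oxy]-3,4,5,6-tetramethoxyphenyl}(4-methoxyphenyl)methyl]-4-[(R)-(4-methoxyphenyl)(2,4,6-trimethoxyphenyl)methyl]furan-2,5-dione, via bis(trimethylsilyloxy)furan 17 (not isolated)
Conditions: TMSOTf (2.5 equiv), Et3N (3 equiv), CH2Cl2, 0 °C to rt; evaporate, extract into pentane/PhMe, filter; then Br2 (1.0 equiv), CH2Cl2, −78 °C; pH 7 buffer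
Reagents that add atoms: none
Why: Twofold O-silylation and enolisation gives the aromatic 2,5-bis(silyloxy)furan, a known dienol form of succinic anhydrides, and its two-electron oxidation by bromine (C-bromination, then loss of bromotrimethylsilane) can only place the double bond between the two former α-carbons inside the ring. The amine salt is removed before the oxidation because the C4 and C4' hydrogens of 18 are vinylogously acidic. All C3/C3' isomers converge on one compound.

Step 8
Reactants: 18 maleic anhydride benzyl carbonate
Product: 21 methyl (2Z,3R)-3-(4-methoxyphenyl)-2-[(4R)-5,6,7,8-tetramethoxy-4-(4-methoxyphenyl)-2-oxochroman-3-ylidene]-3-(2,4,6-trimethoxyphenyl)propanoate, via phenol maleic anhydride 19 (not isolated), via Z-alkylidene lactone acid 20 (not isolated)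
Conditions: H2 (1 atm), 10% Pd/C, EtOAc, rt, short; filter; then TMSCHN2, PhMe/MeOH (9:1), 0 °C to rt
Reagents that add atoms: (trimethylsilyl)diazomethane C[Si](C)(C)C=[N+]=[N-]
Why: Hydrogenolysis of the benzyl carbonate frees the phenol under neutral conditions, and the phenol adds reversibly to the adjacent anhydride carbonyl (6-exo-trig) to give 20. The equilibrium is expected to favour 19, because a carboxylic acid cis to an aryl ester re-closes to the anhydride, but irreversible O-methylation of the acid by the diazoalkane drains it into 21. The Z geometry is inherited from the cyclic anhydride.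

Step 9
Reactants: 21 Z-alkylidene lactone methyl ester
Product: 22 methyl (2R,3R)-3-(4-methoxyphenyl)-2-[(3S,4R)-5,6,7,8-tetramethoxy-4-(4-methoxyphenyl)-2-oxochroman-3-yl]-3-(2,4,6-trimethoxyphenyl)propanoate
Conditions: H2 (60 bar), 10% Pd/C, EtOAc, 40 °C
Reagents that add atoms: none
Why: Heterogeneous syn hydrogenation; the C4' aryl group sits pseudo-axial to avoid 1,3-allylic strain with the exocyclic substituent and shields one face, so both hydrogens arrive anti to it. This sets C3' as S (ring B cis) and, through the Z geometry, C3 as R.

Step 10
Reactants: 22 saturated lactone methyl ester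
Product: 24 (3R,4R,3'S,4'R)-5,7,5',6',7',8'-hexahydroxy-4,4'-bis(4-hydroxyphenyl)-[3,3'-bichromane]-2,2'-dione (target), via nonaphenol lactone acid 23 (not isolated)
Conditions: BBr3 (20 equiv), CH2Cl2, −78 °C to rt; H2O, 0 °C; then HCl (1 M)/THF, 40 °C, argon, degassed solvents
Reagents that add atoms: none
Why: Lewis-acid cleavage of the nine aryl methyl ethers and of the methyl ester (alkyl–oxygen fission), followed by acid-catalysed 6-exo-trig lactonisation of the free acid onto an ortho hydroxyl of the symmetric trihydroxyphenyl ring; either ortho hydroxyl gives the same ring A. The non-basic medium protects the cis C3' centre, and the trans relationship in ring A is already fixed by C3 and C4.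

## Compound list

1 | dimethyl succinate | COC(=O)CCC(=O)OC | starting material
2 | 4-methoxybenzaldehyde | COc1ccc(C=O)cc1 | starting material
3 | (E)-3-(methoxycarbonyl)-4-(4-methoxyphenyl)but-3-enoic acid | COc1ccc(/C=C(/C(=O)OC)CC(=O)O)cc1 | intermediate (not isolated)
4 | (2E,3E)-2,3-bis(4-methoxybenzylidene)butanedioic acid | COc1ccc(/C=C(/C(=O)O)C(=C/c2ccc(OC)cc2)\C(=O)O)cc1 | intermediate
5 | (3E,4E)-3,4-bis(4-methoxybenzylidene)oxolane-2,5-dione | COc1ccc(/C=C2/C(=O)OC(=O)/C2=C/c2ccc(OC)cc2)cc1 | intermediate
6 | 1,2,3,4-tetramethoxybenzene | COc1ccc(OC)c(OC)c1OC | starting material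
7 | N-methyl-N-[(2,3,4,5-tetramethoxyphenyl)methylidene]methanaminium chloride | C[N+](C)=Cc1cc(OC)c(OC)c(OC)c1OC.[Cl-] | intermediate (not isolated)
8 | 2,3,4,5-tetramethoxybenzaldehyde | COc1cc(C=O)c(OC)c(OC)c1OC | intermediate
9 | 2,3,4,5-tetramethoxyphenyl formate | COc1cc(OC=O)c(OC)c(OC)c1OC | intermediate (not isolated)
10 | 2,3,4,5-tetramethoxyphenol | COc1cc(O)c(OC)c(OC)c1OC | intermediate
11 | 1,3,5-trimethoxybenzene | COc1cc(OC)cc(OC)c1 | starting material
12 | (E)-3-(4-methoxyphenyl)-2-[(4R)-5,6,7,8-tetramethoxy-4-(4-methoxyphenyl)-2-oxochroman-3-yl]prop-2-enoic acid (C3' epimers) | OC(=O)/C(=C/c1ccc(OC)cc1)C1C(=O)Oc2c(OC)c(OC)c(OC)c(OC)c2[C@H]1c1ccc(OC)cc1 | intermediate (not isolated)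
13 | (3R)-3-(4-methoxyphenyl)-2-[(4R)-5,6,7,8-tetramethoxy-4-(4-methoxyphenyl)-2-oxochroman-3-yl]-3-(2,4,6-trimethoxyphenyl)propanoic acid (mixture at C2 of the acid and C3 of the chromanone) | OC(=O)C([C@H](c1ccc(OC)cc1)c1c(OC)cc(OC)cc1OC)C1C(=O)Oc2c(OC)c(OC)c(OC)c(OC)c2[C@H]1c1ccc(OC)cc1 | intermediate
14 | 2-[(R)-(2-hydroxy-3,4,5,6-tetramethoxyphenyl)(4-methoxyphenyl)methyl]-3-[(R)-(4-methoxyphenyl)(2,4,6-trimethoxyphenyl)methyl]butanedioic acid (mixture at C2 and C3) | OC(=O)C([C@H](c1ccc(OC)cc1)c1c(OC)cc(OC)cc1OC)C(C(=O)O)[C@H](c1ccc(OC)cc1)c1c(O)c(OC)c(OC)c(OC)c1OC | intermediate (not isolated)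
15 | 2-[(R)-{2-[(benzyloxycarbonyl)oxy]-3,4,5,6-tetramethoxyphenyl}(4-methoxyphenyl)methyl]-3-[(R)-(4-methoxyphenyl)(2,4,6-trimethoxyphenyl)methyl]butanedioic acid (mixture at C2 and C3) | OC(=O)C([C@H](c1ccc(OC)cc1)c1c(OC)cc(OC)cc1OC)C(C(=O)O)[C@H](c1ccc(OC)cc1)c1c(OC(=O)OCc2ccccc2)c(OC)c(OC)c(OC)c1OC | intermediate (not isolated)
16 | 3-[(R)-{2-[(benzyloxycarbonyl)oxy]-3,4,5,6-tetramethoxyphenyl}(4-methoxyphenyl)methyl]-4-[(R)-(4-methoxyphenyl)(2,4,6-trimethoxyphenyl)methyl]oxolane-2,5-dione (cis/trans mixture) | O=C1OC(=O)C([C@H](c2ccc(OC)cc2)c2c(OC)cc(OC)cc2OC)C1[C@H](c1ccc(OC)cc1)c1c(OC(=O)OCc2ccccc2)c(OC)c(OC)c(OC)c1OC | intermediate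
17 | 3-[(R)-{2-[(benzyloxycarbonyl)oxy]-3,4,5,6-tetramethoxyphenyl}(4-methoxyphenyl)methyl]-4-[(R)-(4-methoxyphenyl)(2,4,6-trimethoxyphenyl)methyl]-2,5-bis(trimethylsilyloxy)furan | C[Si](C)(C)Oc1oc(O[Si](C)(C)C)c([C@H](c2ccc(OC)cc2)c2c(OC)cc(OC)cc2OC)c1[C@H](c1ccc(OC)cc1)c1c(OC(=O)OCc2ccccc2)c(OC)c(OC)c(OC)c1OC | intermediate (not isolated)
18 | 3-[(R)-{2-[(benzyloxycarbonyl)oxy]-3,4,5,6-tetramethoxyphenyl}(4-methoxyphenyl)methyl]-4-[(R)-(4-methoxyphenyl)(2,4,6-trimethoxyphenyl)methyl]furan-2,5-dione | O=C1OC(=O)C([C@H](c2ccc(OC)cc2)c2c(OC)cc(OC)cc2OC)=C1[C@H](c1ccc(OC)cc1)c1c(OC(=O)OCc2ccccc2)c(OC)c(OC)c(OC)c1OC | intermediate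
19 | 3-[(R)-(2-hydroxy-3,4,5,6-tetramethoxyphenyl)(4-methoxyphenyl)methyl]-4-[(R)-(4-methoxyphenyl)(2,4,6-trimethoxyphenyl)methyl]furan-2,5-dione | O=C1OC(=O)C([C@H](c2ccc(OC)cc2)c2c(OC)cc(OC)cc2OC)=C1[C@H](c1ccc(OC)cc1)c1c(O)c(OC)c(OC)c(OC)c1OC | intermediate (not isolated)
20 | (2Z,3R)-3-(4-methoxyphenyl)-2-[(4R)-5,6,7,8-tetramethoxy-4-(4-methoxyphenyl)-2-oxochroman-3-ylidene]-3-(2,4,6-trimethoxyphenyl)propanoic acid | OC(=O)/C([C@H](c1ccc(OC)cc1)c1c(OC)cc(OC)cc1OC)=C1\C(=O)Oc2c(OC)c(OC)c(OC)c(OC)c2[C@H]1c1ccc(OC)cc1 | intermediate (not isolated)
21 | methyl (2Z,3R)-3-(4-methoxyphenyl)-2-[(4R)-5,6,7,8-tetramethoxy-4-(4-methoxyphenyl)-2-oxochroman-3-ylidene]-3-(2,4,6-trimethoxyphenyl)propanoate | COC(=O)/C([C@H](c1ccc(OC)cc1)c1c(OC)cc(OC)cc1OC)=C1\C(=O)Oc2c(OC)c(OC)c(OC)c(OC)c2[C@H]1c1ccc(OC)cc1 | intermediate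
22 | methyl (2R,3R)-3-(4-methoxyphenyl)-2-[(3S,4R)-5,6,7,8-tetramethoxy-4-(4-methoxyphenyl)-2-oxochroman-3-yl]-3-(2,4,6-trimethoxyphenyl)propanoate | COC(=O)[C@H]([C@H](c1ccc(OC)cc1)c1c(OC)cc(OC)cc1OC)[C@H]1C(=O)Oc2c(OC)c(OC)c(OC)c(OC)c2[C@H]1c1ccc(OC)cc1 | intermediate
23 | (2R,3R)-3-(4-hydroxyphenyl)-2-[(3S,4R)-5,6,7,8-tetrahydroxy-4-(4-hydroxyphenyl)-2-oxochroman-3-yl]-3-(2,4,6-trihydroxyphenyl)propanoic acid | OC(=O)[C@H]([C@H](c1ccc(O)cc1)c1c(O)cc(O)cc1O)[C@H]1C(=O)Oc2c(O)c(O)c(O)c(O)c2[C@H]1c1ccc(O)cc1 | intermediate (not isolated)
24 | (3R,4R,3'S,4'R)-5,7,5',6',7',8'-hexahydroxy-4,4'-bis(4-hydroxyphenyl)-[3,3'-bichromane]-2,2'-dione | O=C1Oc2cc(O)cc(O)c2[C@@H](c2ccc(O)cc2)[C@@H]1[C@H]1C(=O)Oc2c(O)c(O)c(O)c(O)c2[C@H]1c1ccc(O)cc1 | target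

## Step count and least certain steps

Total: 10 steps. Longest linear sequence: 8 steps (1, 2, 5, 6, 7, 8, 9, 10; the branch 3, 4, 5 to 10 is equally long).

Step 5 (key step). The second arylation may fail to proceed, because a free α-substituted cinnamic acid is a weak acceptor for a catalytic chiral acid. Facial selectivity at C4 may be low or mismatched, because 11 offers no hydrogen-bond handle. The required equal facial sense at both carbons is unproven. The fallback uses known acid-mediated hydroarylation without asymmetric induction and sets out from 5 with 10 and 11. Trifluoroacetic acid in CH2Cl2 at rt should give the racemic ring B lactone cinnamic acid F1, and addition of 11 at 40 °C the stereoisomer mixture of the lactone acid F2. The sequence of step 6 then passes through the stereoisomer mixtures of the phenol diacid F3 and the benzyl carbonate diacid F4 to the succinic anhydride benzyl carbonate F5. The sequence of step 7 passes through the bis(trimethylsilyloxy)furan F6 to the maleic anhydride benzyl carbonate F7, which consists of only two racemic diastereomers because C3 and C3' are erased. The like diastereomer is separated on silica and resolved by preparative chromatography on a chiral stationary phase, which returns to the route at 18 at the cost of at least half of the material.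

Step 9. Hydrogen uptake may be very slow on a tetrasubstituted alkene flanked by two diarylmethyl groups. Palladium hydride may move the double bond into conjugation with the aryl groups, which would erase C4 or C4'. Facial selectivity may be incomplete. The fallback replaces hydrogenation by kinetic protonation and sets out from 17. Protonation at −78 °C (MeOH, AcOH) should deliver the second proton anti to the substituent just created and so give cis-anhydrides, among them the (3R,3'S)-cis-succinic anhydride benzyl carbonate F8; no bias between the two faces of the furan is expected in the first protonation, so at best about half of the material follows this course. Hydrogenolysis (H2, 1 atm, Pd/C) gives the (3R,3'S)-cis-succinic anhydride phenol F9, which in the saturated series should close ring B spontaneously to the (3R,3'S)-lactone acid F10. Esterification with TMSCHN2 and chromatographic removal of the isomeric material return to the route at 22.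

Step 8. The ring–chain equilibrium between 19 and 20 may be established slowly or lie very far on the anhydride side. The diazoalkane may undergo dipolar cycloaddition to the electron-poor alkene. The alkene may be partly reduced during hydrogenolysis. The fallback replaces capture of the minor acid form by transesterification and sets out from 19. Acidic methanol with a water scavenger (MeOH, HC(OMe)3, H2SO4 cat., 50 °C) should give the dimethyl Z-maleate phenol F11. Acid-catalysed lactonisation with removal of methanol (camphorsulfonic acid cat., PhMe, 80 °C) then closes ring B on the cis ester and returns to the route at 21.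

Step 7. Bis-silylation of the crowded anhydride may be incomplete. Bromine may attack the trimethoxyphenyl ring, which has two free positions. Residual amine may remove the vinylogously acidic C4 or C4' hydrogen of the product and erode its configuration. The fallback avoids electrophilic bromine and sets out from 17. PhSeCl (1.0 equiv, −78 °C) followed by aqueous work-up should give the α-phenylselanyl succinic anhydride F12. Oxidation with H2O2 at 0 °C gives the selenoxide F13, whose syn elimination towards the carbonyl-activated ring hydrogen returns to the route at 18. Only the isomer with selenium cis to that hydrogen can eliminate into the ring; because the hydrogen is α to a carbonyl, F12 can be equilibrated towards this isomer beforehand.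

Step 10. Cleavage of the contiguous, crowded methoxy groups of ring B may be incomplete. The tetrahydroxylated ring may oxidise in air during isolation. Prolonged contact with acid may epimerise C3'. The fallback changes the isolation strategy and sets out from 22. After the same ether cleavage and lactonisation, the crude product is acetylated without base (Ac2O, H2SO4 cat.) to the octaacetate of 24 F14, which is stable to air and chromatography and allows removal of any C3' epimer. Acid-catalysed methanolysis (HCl, MeOH, 0 °C to rt), followed by brief warming in aqueous HCl/THF to re-close any opened lactone, returns to the route at 24.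

Step 1. The second condensation must take place on the carboxylate salt of 3, which is deprotonated reluctantly, so the reaction may stop after one condensation or be overtaken by self-condensation of the aldehyde. The fallback is the stepwise Stobbe sequence and sets out from 1 and 2. t-BuOK in t-BuOH with one equivalent of 2 gives 3, which is isolated. Esterification (MeOH, H2SO4 cat.) gives dimethyl (E)-2-(4-methoxybenzylidene)succinate F15. A second Stobbe condensation with 2 (NaOMe, MeOH, reflux) gives (E,E)-bis(4-methoxybenzylidene)succinic acid monomethyl ester F16. Saponification (NaOH aq, then HCl) returns to the route at 4.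

## Further compounds

F1 | step 5 | racemic ring B lactone cinnamic acid (constitution of 12) | OC(=O)/C(=C/c1ccc(OC)cc1)C1C(=O)Oc2c(OC)c(OC)c(OC)c(OC)c2C1c1ccc(OC)cc1
F2 | step 5 | stereoisomer mixture of the lactone acid (constitution of 13) | OC(=O)C(C(c1ccc(OC)cc1)c1c(OC)cc(OC)cc1OC)C1C(=O)Oc2c(OC)c(OC)c(OC)c(OC)c2C1c1ccc(OC)cc1
F3 | step 5 | stereoisomer mixture of the phenol diacid (constitution of 14) | OC(=O)C(C(c1ccc(OC)cc1)c1c(OC)cc(OC)cc1OC)C(C(=O)O)C(c1ccc(OC)cc1)c1c(O)c(OC)c(OC)c(OC)c1OC
F4 | step 5 | stereoisomer mixture of the benzyl carbonate diacid (constitution of 15) | OC(=O)C(C(c1ccc(OC)cc1)c1c(OC)cc(OC)cc1OC)C(C(=O)O)C(c1ccc(OC)cc1)c1c(OC(=O)OCc2ccccc2)c(OC)c(OC)c(OC)c1OC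
F5 | step 5 | stereoisomer mixture of the succinic anhydride benzyl carbonate (constitution of 16) | O=C1OC(=O)C(C(c2ccc(OC)cc2)c2c(OC)cc(OC)cc2OC)C1C(c1ccc(OC)cc1)c1c(OC(=O)OCc2ccccc2)c(OC)c(OC)c(OC)c1OC
F6 | step 5 | stereoisomer mixture of the bis(trimethylsilyloxy)furan (constitution of 17) | C[Si](C)(C)Oc1oc(O[Si](C)(C)C)c(C(c2ccc(OC)cc2)c2c(OC)cc(OC)cc2OC)c1C(c1ccc(OC)cc1)c1c(OC(=O)OCc2ccccc2)c(OC)c(OC)c(OC)c1OC
F7 | step 5 | stereoisomer mixture of the maleic anhydride benzyl carbonate (constitution of 18) | O=C1OC(=O)C(C(c2ccc(OC)cc2)c2c(OC)cc(OC)cc2OC)=C1C(c1ccc(OC)cc1)c1c(OC(=O)OCc2ccccc2)c(OC)c(OC)c(OC)c1OC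
F8 | step 9 | (3R,3'S)-cis-succinic anhydride benzyl carbonate (target numbering; diarylmethine carbons R,R) | O=C1OC(=O)[C@H]([C@H](c2ccc(OC)cc2)c2c(OC)cc(OC)cc2OC)[C@@H]1[C@H](c1ccc(OC)cc1)c1c(OC(=O)OCc2ccccc2)c(OC)c(OC)c(OC)c1OC
F9 | step 9 | (3R,3'S)-cis-succinic anhydride phenol | O=C1OC(=O)[C@H]([C@H](c2ccc(OC)cc2)c2c(OC)cc(OC)cc2OC)[C@@H]1[C@H](c1ccc(OC)cc1)c1c(O)c(OC)c(OC)c(OC)c1OC
F10 | step 9 | (2R,3R)-3-(4-methoxyphenyl)-2-[(3S,4R)-5,6,7,8-tetramethoxy-4-(4-methoxyphenyl)-2-oxochroman-3-yl]-3-(2,4,6-trimethoxyphenyl)propanoic acid | OC(=O)[C@H]([C@H](c1ccc(OC)cc1)c1c(OC)cc(OC)cc1OC)[C@H]1C(=O)Oc2c(OC)c(OC)c(OC)c(OC)c2[C@H]1c1ccc(OC)cc1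
F11 | step 8 | dimethyl (Z)-2-[(R)-(2-hydroxy-3,4,5,6-tetramethoxyphenyl)(4-methoxyphenyl)methyl]-3-[(R)-(4-methoxyphenyl)(2,4,6-trimethoxyphenyl)methyl]but-2-enedioate | COC(=O)/C([C@H](c1ccc(OC)cc1)c1c(OC)cc(OC)cc1OC)=C(\C(=O)OC)[C@H](c1ccc(OC)cc1)c1c(O)c(OC)c(OC)c(OC)c1OC
F12 | step 7 | α-phenylselanyl succinic anhydride benzyl carbonate (regioisomer shown; diarylmethine carbons as in 16; ring carbons as a mixture) | O=C1OC(=O)C([Se]c2ccccc2)([C@H](c2ccc(OC)cc2)c2c(OC)cc(OC)cc2OC)C1[C@H](c1ccc(OC)cc1)c1c(OC(=O)OCc2ccccc2)c(OC)c(OC)c(OC)c1OC
F13 | step 7 | α-phenylseleninyl succinic anhydride benzyl carbonate (selenoxide of F12; not isolated) | O=C1OC(=O)C([Se](=O)c2ccccc2)([C@H](c2ccc(OC)cc2)c2c(OC)cc(OC)cc2OC)C1[C@H](c1ccc(OC)cc1)c1c(OC(=O)OCc2ccccc2)c(OC)c(OC)c(OC)c1OC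
F14 | step 10 | octaacetate of 24 | O=C1Oc2cc(OC(C)=O)cc(OC(C)=O)c2[C@@H](c2ccc(OC(C)=O)cc2)[C@@H]1[C@H]1C(=O)Oc2c(OC(C)=O)c(OC(C)=O)c(OC(C)=O)c(OC(C)=O)c2[C@H]1c1ccc(OC(C)=O)cc1
F15 | step 1 | dimethyl (E)-2-(4-methoxybenzylidene)succinate | COc1ccc(/C=C(/C(=O)OC)CC(=O)OC)cc1
F16 | step 1 | (E,E)-bis(4-methoxybenzylidene)succinic acid monomethyl ester | COc1ccc(/C=C(/C(=O)O)C(=C/c2ccc(OC)cc2)\C(=O)OC)cc1
A1 | alternative 1 | 4-nitrophenyl 2-[5,6,7,8-tetramethoxy-4-(4-methoxyphenyl)-2-oxo-2H-chromen-3-yl]acetate | O=C(Cc1c(-c2ccc(OC)cc2)c2c(OC)c(OC)c(OC)c(OC)c2oc1=O)Oc1ccc([N+](=O)[O-])cc1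
A2 | alternative 1 | 2-[hydroxy(4-methoxyphenyl)methyl]-3,5-dimethoxyphenol (racemic) | COc1cc(O)c(C(O)c2ccc(OC)cc2)c(OC)c1
A3 | alternative 1 | (3R,4R)-ring A lactone attached at C3 to the 4-arylcoumarin of ring B | O=C1Oc2cc(OC)cc(OC)c2[C@@H](c2ccc(OC)cc2)[C@@H]1c1c(-c2ccc(OC)cc2)c2c(OC)c(OC)c(OC)c(OC)c2oc1=O
A4 | alternative 2 | 2-[(1R,2Z,4R)-1,4-bis(4-methoxyphenyl)-4-(pentamethoxyphenyl)but-2-en-1-yl]-3,5-dimethoxyphenyl carbonochloridate | ClC(=O)Oc1cc(OC)cc(OC)c1[C@@H](c1ccc(OC)cc1)/C=C\[C@H](c1ccc(OC)cc1)c1c(OC)c(OC)c(OC)c(OC)c1OC
A5 | alternative 2 | trans ring A lactone carrying the C2' methyl ester and the pentamethoxyphenyl group | O=C1Oc2cc(OC)cc(OC)c2[C@@H](c2ccc(OC)cc2)[C@@H]1[C@H]([C@H](c1ccc(OC)cc1)c1c(OC)c(OC)c(OC)c(OC)c1OC)C(=O)OC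
A6 | alternative 3 | 4-nitrophenyl 2-[(3S,4R)-5,7-dimethoxy-4-(4-methoxyphenyl)-2-oxochroman-3-yl]acetate | O=C1Oc2cc(OC)cc(OC)c2[C@@H](c2ccc(OC)cc2)[C@@H]1CC(=O)Oc1ccc([N+](=O)[O-])cc1
A7 | alternative 3 | 2-[hydroxy(4-methoxyphenyl)methyl]-3,4,5,6-tetramethoxyphenol (racemic) | COc1c(O)c(C(O)c2ccc(OC)cc2)c(OC)c(OC)c1OC
A8 | alternative 3 | octa-O-methyl ether of 24 | O=C1Oc2cc(OC)cc(OC)c2[C@@H](c2ccc(OC)cc2)[C@@H]1[C@H]1C(=O)Oc2c(OC)c(OC)c(OC)c(OC)c2[C@H]1c1ccc(OC)cc1
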